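**Plan**

- Cuts: the C2–O1 hemiketal bond is opened to the C2/C3/C4 1,3-diketone, which is folded into a 3,5-disubstituted isoxazole (C4 = isoxazole C3, C2 = isoxazole C5). Ring A is cut at C4a–C5 and C8–C8a, and the isoxazole is cut into a nitrile oxide and a terminal alkyne.
- Feature used: ring A is a 5-heptylresorcinol with the acyl carbon C4 on C4a. C5 to C8 with the heptyl chain are the carbons of undec-3-en-2-one. C4a and C8a are the α-carbon and carbonyl carbon of an acetate whose α-substituent, isoxazole C3, is C4 in masked form.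
- Forward order: ring B side chain (benzyl bromide to silylpropyne, formylation, oxidation, benzyl ester), then the isoxazole by cycloaddition, then ring A by Michael–Dieckmann annulation and aromatisation.
- One hydrogenolysis then removes all benzyl groups and opens the isoxazole; ring C (the pyranone) closes last by hemiketalisation.
- Stereochemistry: C2 is the only stereocentre and is a hemiketal carbon. It forms as a racemate in the last closure and the (R)-enantiomer is taken by preparative chromatography on a chiral phase, with the (S)-antipode re-equilibrated through the open diketone and recycled. The two centres made in the annulation are erased on aromatisation.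

Key step: step 8

Assumption: C2 is taken to hold its configuration in cold, neutral, aprotic media (ring–chain tautomerism needing acid or base), the 2-hydroxychromanone is taken to be the favoured ring tautomer of the open diketo acid, and 3,5-bis(benzyloxy)benzyl bromide and methyl 3-nitropropanoate are taken as commercial.

**Route**

Step 1
Reactants: 1 ethynyltrimethylsilane; 2 1,3-bis(benzyloxy)-5-(bromomethyl)benzene
Product: 4 {3-[3,5-bis(benzyloxy)phenyl]prop-1-yn-1-yl}(trimethyl)silane, via alkynylmagnesium bromide 3 (not isolated)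
Conditions: 1, EtMgBr, THF, 0 °C to rt; then 2, CuBr (10 mol%), reflux
Reagents that add atoms: none
Why: Copper-catalysed coupling of an alkynyl Grignard reagent with a benzylic bromide is a standard entry to 3-aryl-1-silylpropynes, and the silyl cap blocks double alkylation and propargyl–allene isomerisation.

Step 2
Reactants: 4 {3-[3,5-bis(benzyloxy)phenyl]prop-1-yn-1-yl}(trimethyl)silane
Product: 6 2,4-bis(benzyloxy)-6-[3-(trimethylsilyl)prop-2-yn-1-yl]benzaldehyde, via aryl iminium chloride 5 (not isolated)
Conditions: POCl3, DMF, 0 to 50 °C; then aq. NaOAc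
Reagents that add atoms: N,N-dimethylformamide, CN(C)C=O; water, O
Why: Vilsmeier–Haack formylation of a 5-alkylresorcinol diether should go ortho to the alkyl group and para to one ether, the position between the two ethers being the more hindered, as is usual for orcinol-type ethers.

Step 3
Reactants: 6 2,4-bis(benzyloxy)-6-[3-(trimethylsilyl)prop-2-yn-1-yl]benzaldehyde
Product: 7 2,4-bis(benzyloxy)-6-[3-(trimethylsilyl)prop-2-yn-1-yl]benzoic acid
Conditions: NaClO2, NaH2PO4, 2-methylbut-2-ene, t-BuOH–THF–H2O, 0 °C to rt
Reagents that add atoms: sodium chlorite, [Na+].[O-]Cl=O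
Why: Pinnick oxidation converts hindered, electron-rich benzaldehydes to acids without touching alkynes or benzyl ethers, the alkene scavenger removing hypochlorite before it can chlorinate the ring.

Step 4
Reactants: 7 2,4-bis(benzyloxy)-6-[3-(trimethylsilyl)prop-2-yn-1-yl]benzoic acid
Product: 8 benzyl 2,4-bis(benzyloxy)-6-[3-(trimethylsilyl)prop-2-yn-1-yl]benzoate
Conditions: BnBr, KHCO3, DMF, 40 °C
Reagents that add atoms: benzyl bromide, BrCc1ccccc1
Why: SN2 O-alkylation of the carboxylate is insensitive to the two ortho substituents, and hydrogencarbonate is too weak a base to isomerise the propargylic methylene.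

Step 5
Reactants: 8 benzyl 2,4-bis(benzyloxy)-6-[3-(trimethylsilyl)prop-2-yn-1-yl]benzoate
Product: 9 benzyl 2,4-bis(benzyloxy)-6-(prop-2-yn-1-yl)benzoate
Conditions: Bu4NF, AcOH, THF, 0 °C
Reagents that add atoms: none
Why: Fluoride-mediated protodesilylation of the alkynylsilane, buffered with acetic acid so that the acidic propargylic position does not isomerise to the allene.

Step 6
Reactants: 9 benzyl 2,4-bis(benzyloxy)-6-(prop-2-yn-1-yl)benzoate; 10 methyl 3-nitropropanoate
Product: 12 benzyl 2,4-bis(benzyloxy)-6-{[3-(2-methoxy-2-oxoethyl)isoxazol-5-yl]methyl}benzoate, via nitrile oxide 11 (not isolated)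
Conditions: PhNCO, Et3N (cat.), toluene, rt to 60 °C, slow addition of 10
Reagents that add atoms: none
Why: Mukaiyama dehydration of the primary nitro compound gives the nitrile oxide, whose 1,3-dipolar (Huisgen) cycloaddition to a terminal alkyne places the alkyne substituent at isoxazole C5; slow generation keeps the dipole dilute against furoxan formation, and the weak amine base is not expected to eliminate nitrite.

Step 7
Reactants: 13 octanal; 14 1-(triphenylphosphoranylidene)propan-2-one
Product: 15 (E)-undec-3-en-2-one
Conditions: CH2Cl2, rt to 40 °C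
Reagents that add atoms: none
Why: Wittig olefination with a stabilised acyl ylide gives the (E)-enone under thermodynamic control of oxaphosphetane formation and avoids the self-condensation of an acetone aldol route.

Step 8
Reactants: 12 benzyl 2,4-bis(benzyloxy)-6-{[3-(2-methoxy-2-oxoethyl)isoxazol-5-yl]methyl}benzoate; 15 (E)-undec-3-en-2-one
Product: 17 benzyl 2,4-bis(benzyloxy)-6-{[3-(trans-6-heptyl-2,4-dioxocyclohexyl)isoxazol-5-yl]methyl}benzoate (racemate), via Michael adduct 16 (not isolated)
Conditions: KOtBu (1.3 equiv), THF–t-BuOH, 0 °C, 15 added slowly; then 60 °C; aq. HCl to pH 3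
Reagents that add atoms: none
Why: tert-Butoxide deprotonates the ester α-carbon of 12, the most acidic C–H because it is flanked by the ester and the isoxazole C=N; the enolate adds to the β-carbon of 15 to form C4a–C5 and give 16, whose methyl-ketone enolate then attacks the methyl ester and expels methoxide to form C8–C8a, the dione enolate being the thermodynamic sink. The closest known reaction type is the Michael–Dieckmann (Michael–Claisen) condensation of malonates and arylacetates with alk-3-en-2-ones to cyclohexane-1,3-diones, the usual entry to 5-alkylresorcinols. The six-membered ring closes in a 6-exo-trig (enolexo) mode on the ester carbonyl. The two new stereocentres, C4a and C5, are under thermodynamic control because C4a is epimerisable, so the diequatorial trans racemate should prevail, and both are destroyed in step 9. The step needs C–C bond formation at the acetate carbon only and Claisen instead of aldol closure: the isoxazole holds C4 as a non-electrophilic C=N so the ester is the only acceptor within reach, the 5-methylene is judged several pKa units less acidic than the ester α-carbon, and the non-nucleophilic base spares the di-ortho-substituted benzyl benzoate.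

Step 9
Reactants: 17 benzyl 2,4-bis(benzyloxy)-6-{[3-(trans-6-heptyl-2,4-dioxocyclohexyl)isoxazol-5-yl]methyl}benzoate (racemate)
Product: 19 benzyl 2,4-bis(benzyloxy)-6-{[3-(2-heptyl-4,6-dihydroxyphenyl)isoxazol-5-yl]methyl}benzoate, via bromodione 18 (not isolated)
Conditions: Br2 (1.0 equiv), DMF, 0 °C; then 70 °C
Reagents that add atoms: none
Why: Halogenation–dehydrohalogenation aromatisation of a 4,5-disubstituted cyclohexane-1,3-dione: the enol carbon C8 is brominated far faster than any arene, and loss of HBr on warming leaves the resorcinol, as in the preparation of alkylresorcylates.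

Step 10
Reactants: 19 benzyl 2,4-bis(benzyloxy)-6-{[3-(2-heptyl-4,6-dihydroxyphenyl)isoxazol-5-yl]methyl}benzoate
Product: 22 rac-2-[(5-heptyl-2,7-dihydroxy-4-oxo-3,4-dihydro-2H-chromen-2-yl)methyl]-4,6-dihydroxybenzoic acid, via enaminone 20 (not isolated), via open-chain diketone 21 (not isolated)
Conditions: H2 (1 atm), Pd/C (10% Pd on carbon), EtOAc–MeOH, rt; filter, concentrate; then 0.5 M aq. HCl, THF, 0 °C to rt
Reagents that add atoms: water, O
Why: Catalytic hydrogenolysis removes the three O-benzyl groups and cleaves the weak isoxazole N–O bond to the Z-enaminone; cold dilute acid then hydrolyses the vinylogous amide to the 1,3-diketone, whose C2 carbonyl is captured by the C8a hydroxyl in a 6-exo-trig hemiketalisation, giving C2 as a racemate while avoiding dehydration to the chromone.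

Step 11
Reactants: 22 rac-2-[(5-heptyl-2,7-dihydroxy-4-oxo-3,4-dihydro-2H-chromen-2-yl)methyl]-4,6-dihydroxybenzoic acid
Product: 23 2-{[(2R)-5-heptyl-2,7-dihydroxy-4-oxo-3,4-dihydro-2H-chromen-2-yl]methyl}-4,6-dihydroxybenzoic acid
Conditions: preparative chiral SFC, immobilised amylose tris(3,5-dimethylphenylcarbamate) phase, CO2–MeCN, 20 °C; fractions evaporated cold
Reagents that add atoms: none
Why: Resolution by preparative chromatography on a chiral stationary phase separates the enantiomers without any bond change; the (R)-isomer, to be assigned by circular dichroism against a computed curve, is kept cold and neutral so that ring–chain tautomerism cannot scramble C2, and the (S)-isomer is re-equilibrated with a trace of acid and resubmitted.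

**Compound list**

1 | ethynyltrimethylsilane | C#C[Si](C)(C)C | starting material
2 | 1,3-bis(benzyloxy)-5-(bromomethyl)benzene | BrCc1cc(OCc2ccccc2)cc(OCc2ccccc2)c1 | starting material
3 | [(trimethylsilyl)ethynyl]magnesium bromide (not isolated) | C[Si](C)(C)C#C[Mg]Br | intermediate
4 | {3-[3,5-bis(benzyloxy)phenyl]prop-1-yn-1-yl}(trimethyl)silane | C[Si](C)(C)C#CCc1cc(OCc2ccccc2)cc(OCc2ccccc2)c1 | intermediate
5 | N-{2,4-bis(benzyloxy)-6-[3-(trimethylsilyl)prop-2-yn-1-yl]benzylidene}-N-methylmethanaminium chloride (not isolated) | C[N+](C)=Cc1c(CC#C[Si](C)(C)C)cc(OCc2ccccc2)cc1OCc1ccccc1.[Cl-] | intermediate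
6 | 2,4-bis(benzyloxy)-6-[3-(trimethylsilyl)prop-2-yn-1-yl]benzaldehyde | O=Cc1c(CC#C[Si](C)(C)C)cc(OCc2ccccc2)cc1OCc1ccccc1 | intermediate
7 | 2,4-bis(benzyloxy)-6-[3-(trimethylsilyl)prop-2-yn-1-yl]benzoic acid | OC(=O)c1c(CC#C[Si](C)(C)C)cc(OCc2ccccc2)cc1OCc1ccccc1 | intermediate
8 | benzyl 2,4-bis(benzyloxy)-6-[3-(trimethylsilyl)prop-2-yn-1-yl]benzoate | C[Si](C)(C)C#CCc1cc(OCc2ccccc2)cc(OCc2ccccc2)c1C(=O)OCc1ccccc1 | intermediate
9 | benzyl 2,4-bis(benzyloxy)-6-(prop-2-yn-1-yl)benzoate | C#CCc1cc(OCc2ccccc2)cc(OCc2ccccc2)c1C(=O)OCc1ccccc1 | intermediate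
10 | methyl 3-nitropropanoate | COC(=O)CC[N+](=O)[O-] | starting material
11 | methyl cyanoacetate N-oxide, the nitrile oxide (not isolated) | COC(=O)CC#[N+][O-] | intermediate
12 | benzyl 2,4-bis(benzyloxy)-6-{[3-(2-methoxy-2-oxoethyl)isoxazol-5-yl]methyl}benzoate | COC(=O)Cc1cc(Cc2cc(OCc3ccccc3)cc(OCc3ccccc3)c2C(=O)OCc2ccccc2)on1 | intermediate
13 | octanal | CCCCCCCC=O | starting material
14 | 1-(triphenylphosphoranylidene)propan-2-one | CC(=O)C=P(c1ccccc1)(c1ccccc1)c1ccccc1 | starting material
15 | (E)-undec-3-en-2-one | CCCCCCC/C=C/C(C)=O | intermediate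
16 | benzyl 2,4-bis(benzyloxy)-6-{[3-(3-heptyl-1-methoxy-1,5-dioxohexan-2-yl)isoxazol-5-yl]methyl}benzoate (diastereomer mixture, not isolated) | COC(=O)C(c1cc(Cc2cc(OCc3ccccc3)cc(OCc3ccccc3)c2C(=O)OCc2ccccc2)on1)C(CCCCCCC)CC(C)=O | intermediate
17 | benzyl 2,4-bis(benzyloxy)-6-{[3-(trans-6-heptyl-2,4-dioxocyclohexyl)isoxazol-5-yl]methyl}benzoate (racemic, one enantiomer drawn) | O=C1CC(=O)[C@@H](c2cc(Cc3cc(OCc4ccccc4)cc(OCc4ccccc4)c3C(=O)OCc3ccccc3)on2)[C@H](CCCCCCC)C1 | intermediate
18 | benzyl 2,4-bis(benzyloxy)-6-{[3-(3-bromo-6-heptyl-2,4-dioxocyclohexyl)isoxazol-5-yl]methyl}benzoate (not isolated) | O=C1CC(CCCCCCC)C(c2cc(Cc3cc(OCc4ccccc4)cc(OCc4ccccc4)c3C(=O)OCc3ccccc3)on2)C(=O)C1Br | intermediate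
19 | benzyl 2,4-bis(benzyloxy)-6-{[3-(2-heptyl-4,6-dihydroxyphenyl)isoxazol-5-yl]methyl}benzoate | CCCCCCCc1cc(O)cc(O)c1-c1cc(Cc2cc(OCc3ccccc3)cc(OCc3ccccc3)c2C(=O)OCc2ccccc2)on1 | intermediate
20 | 2-[(3Z)-4-amino-4-(2-heptyl-4,6-dihydroxyphenyl)-2-oxobut-3-en-1-yl]-4,6-dihydroxybenzoic acid (not isolated) | CCCCCCCc1cc(O)cc(O)c1/C(N)=C/C(=O)Cc1cc(O)cc(O)c1C(=O)O | intermediate
21 | 2-[4-(2-heptyl-4,6-dihydroxyphenyl)-2,4-dioxobutyl]-4,6-dihydroxybenzoic acid (not isolated) | CCCCCCCc1cc(O)cc(O)c1C(=O)CC(=O)Cc1cc(O)cc(O)c1C(=O)O | intermediate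
22 | rac-2-[(5-heptyl-2,7-dihydroxy-4-oxo-3,4-dihydro-2H-chromen-2-yl)methyl]-4,6-dihydroxybenzoic acid | CCCCCCCc1cc(O)cc2c1C(=O)CC(O)(Cc1cc(O)cc(O)c1C(=O)O)O2 | intermediate
23 | 2-{[(2R)-5-heptyl-2,7-dihydroxy-4-oxo-3,4-dihydro-2H-chromen-2-yl]methyl}-4,6-dihydroxybenzoic acid | CCCCCCCc1cc(O)cc2c1C(=O)C[C@@](O)(Cc1cc(O)cc(O)c1C(=O)O)O2 | target

**Step count**

Total: 11 steps. Longest linear sequence: 10 steps (steps 1 to 6 and 8 to 11, from 2 to 23); step 7 is the only side branch.

**Steps most likely to fail**

Step 8. The alkoxide-mediated conjugate addition may stall or revert before the Claisen closure, deprotonation may spread to the doubly benzylic 5-methylene, and the enone may oligomerise under base. The fallback sets out from 12 and comes back at 17, and it separates a Lewis-acid Michael step from the ring closure. Kinetic deprotonation of 12 with LiN(SiMe3)2 in THF at −78 °C and trapping with Me3SiCl should give the ketene silyl acetal F1. Under catalytic Me3SiOTf in CH2Cl2 at −78 °C this adds to 15 (Mukaiyama–Michael addition) to give the silyl enol ether F2, which mild aqueous acid converts to the keto ester 16, now isolated. KOtBu in THF then closes 16 by Dieckmann condensation to 17, so the same two bonds and the same ring are formed without any base being present in the Michael step.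

Step 9. Electrophilic bromine may attack the electron-rich ring B or over-brominate the resorcinol once formed, and the HBr released may strip benzyl groups. The fallback sets out from 12 and comes back at 19, and it moves the oxidation into the four-carbon partner so that no oxidant is needed. Commercial non-1-yne is lithiated with n-BuLi in THF at −78 °C and acylated with N-methoxy-N-methylacetamide to give undec-3-yn-2-one F3. With KOtBu in THF, 12 adds to F3 to give the enone ester F4 in the flask; after double-bond equilibration through its dienolate this closes by Dieckmann condensation on the ester and tautomerises directly to 19.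

Step 11. Ring–chain tautomerism of the hemiketal may erode the enantiomeric purity during chromatography or evaporation. The fallback sets out from 22 and comes back at 23, and it turns this lability into a crystallisation-induced dynamic resolution. Racemic 22 is stirred with 1-phenylethylamine of the appropriate hand in MeCN–EtOAc so that the less soluble diastereomeric salt, the 1-phenylethylammonium salt of the (2R)-acid F5, crystallises while the amine keeps the dissolved material equilibrating through the open diketone. The salt is then broken with cold aqueous KHSO4 and extraction to give 23.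

**Further compounds**

F1 | step 8 | benzyl 2,4-bis(benzyloxy)-6-({3-[2-methoxy-2-(trimethylsilyloxy)ethenyl]isoxazol-5-yl}methyl)benzoate | COC(O[Si](C)(C)C)=Cc1cc(Cc2cc(OCc3ccccc3)cc(OCc3ccccc3)c2C(=O)OCc2ccccc2)on1
F2 | step 8 | benzyl 2,4-bis(benzyloxy)-6-({3-[3-heptyl-1-methoxy-1-oxo-5-(trimethylsilyloxy)hex-4-en-2-yl]isoxazol-5-yl}methyl)benzoate | COC(=O)C(c1cc(Cc2cc(OCc3ccccc3)cc(OCc3ccccc3)c2C(=O)OCc2ccccc2)on1)C(CCCCCCC)C=C(C)O[Si](C)(C)C
F3 | step 9 | undec-3-yn-2-one | CCCCCCCC#CC(C)=O
F4 | step 9 | benzyl 2,4-bis(benzyloxy)-6-{[3-(3-heptyl-1-methoxy-1,5-dioxohex-3-en-2-yl)isoxazol-5-yl]methyl}benzoate | COC(=O)C(c1cc(Cc2cc(OCc3ccccc3)cc(OCc3ccccc3)c2C(=O)OCc2ccccc2)on1)C(CCCCCCC)=CC(C)=O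
F5 | step 11 | 1-phenylethylammonium 2-{[(2R)-5-heptyl-2,7-dihydroxy-4-oxo-3,4-dihydro-2H-chromen-2-yl]methyl}-4,6-dihydroxybenzoate (one enantiomer of the amine, its stereocentre left unspecified in the SMILES) | CCCCCCCc1cc(O)cc2c1C(=O)C[C@@](O)(Cc1cc(O)cc(O)c1C(=O)[O-])O2.CC([NH3+])c1ccccc1
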